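**Plan**

- Retrosynthesis: the C3 formyl group is traced back to a methyl ester and the two free hydroxyls (ring B phenol, side-chain carbinol) to silyl ethers. Four bonds of ring A (C7–C7a, C6–C7, C4–C5, C3a–C4) are then cut in one operation, giving a 2-furyl diazomethyl ketone and a 1-methoxyalkyne.
- Enabling feature: ring A carries OH at C4, the alkyl chain at C5 between two oxygens, OMe at C6 and a lone H at C7, and is fused to the furan at C3a/C7a. This is exactly the pattern left by a furylketene and a 1-methoxyalkyne.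
- Further cuts: furan C2–aryl (Negishi coupling), furan C5–carbonyl (magnesiation/CO2, then diazomethane), and the propargylic C–C bond of the ynol ether (methoxyacetylide plus iodide).
- Forward order: the furan and ring B are bought and joined first, then the diazoketone arm is added. The side chain is attached to the ynol ether separately. Ring A arises last, in the benzannulation, and ester-to-aldehyde adjustment and desilylation finish the route.
- Stereochemistry: the target has no stereocentre and no stereogenic double bond, so nothing has to be set.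

Key step: step 8

Remark: benzofuran numbering (O1, C2, C3, C3a, C4–C7, C7a) is used for the product side; methoxyethyne is assumed not to be purchasable and is generated in the flask as its lithium salt.

**Route**

Step 1
Reactants: 1 4-bromo-3-methoxyphenol
Product: 2 (4-bromo-3-methoxyphenoxy)triisopropylsilane
Conditions: TIPSCl, imidazole, DMF, rt
Reagents that add atoms: triisopropylsilyl chloride, CC(C)[Si](Cl)(C(C)C)C(C)C
Why: Silylation of a phenol with a silyl chloride and imidazole is standard, and the bulky triisopropylsilyl ether should withstand the amide bases, acid chloride formation, irradiation and hydride used later.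

Step 2
Reactants: 3 methyl furan-3-carboxylate; 2 (4-bromo-3-methoxyphenoxy)triisopropylsilane
Product: 6 methyl 2-[2-methoxy-4-(triisopropylsilyloxy)phenyl]furan-3-carboxylate, via furylmagnesium chloride 4 (not isolated), via furylzinc chloride 5 (not isolated)
Conditions: TMPMgCl·LiCl, THF, −40 °C; ZnCl2, −40 °C to rt; then 2, Pd(OAc)2 (2 mol %), SPhos (4 mol %), THF, 50 °C
Reagents that add atoms: none
Why: Ester-directed magnesiation of 3 at C2 by the hindered amide base, transmetalation to zinc and Negishi cross-coupling with aryl bromide 2 under a zerovalent palladium–SPhos catalyst formed from Pd(OAc)2 should forge the C2–aryl bond without touching the ester or the silyl ether.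

Step 3
Reactants: 6 methyl 2-[2-methoxy-4-(triisopropylsilyloxy)phenyl]furan-3-carboxylate
Product: 8 4-(methoxycarbonyl)-5-[2-methoxy-4-(triisopropylsilyloxy)phenyl]furan-2-carboxylic acid, via 5-furylmagnesium chloride 7 (not isolated)
Conditions: TMPMgCl·LiCl, THF, 0 °C to rt; CO2 (gas), −20 °C to rt; cold 1 M HCl work-up
Reagents that add atoms: carbon dioxide, O=C=O
Why: Directed metalation with TMPMgCl·LiCl is expected at C5, the only furan α-position left and more acidic than C4–H (as in the C5 magnesiation of 2-furoates), and the ester-tolerant organomagnesium 7 is then trapped by CO2 (carboxylation of an organomagnesium reagent).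

Step 4
Reactants: 8 4-(methoxycarbonyl)-5-[2-methoxy-4-(triisopropylsilyloxy)phenyl]furan-2-carboxylic acid
Product: 10 methyl 5-(2-diazoacetyl)-2-[2-methoxy-4-(triisopropylsilyloxy)phenyl]furan-3-carboxylate, via acid chloride 9 (not isolated)
Conditions: (COCl)2, DMF (cat.), CH2Cl2, 0 °C to rt; concentrate; CH2N2 (excess), Et2O, 0 °C
Reagents that add atoms: diazomethane, C=[N+]=[N-]
Why: Acid chloride formation under Vilsmeier catalysis followed by acylation of diazomethane (first stage of the Arndt–Eistert sequence) is the standard entry to diazomethyl ketones, a second equivalent of diazomethane scavenging the HCl so that neither the diazo group nor the aryl silyl ether meets acid.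

Step 5
Reactants: 11 3-methylbutane-1,3-diol
Product: 12 4-iodo-2-methylbutan-2-ol
Conditions: PPh3, I2, imidazole, CH2Cl2, 0 °C to rt
Reagents that add atoms: iodine, II
Why: Iodination with PPh3/I2/imidazole (Appel-type, Garegg–Samuelsson conditions) runs by SN2 displacement of an alkoxyphosphonium ion and should therefore select the primary hydroxyl over the tertiary one.

Step 6
Reactants: 12 4-iodo-2-methylbutan-2-ol
Product: 13 triethyl[(4-iodo-2-methylbutan-2-yl)oxy]silane
Conditions: TESOTf, 2,6-lutidine, CH2Cl2, −78 to 0 °C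
Reagents that add atoms: triethylsilyl trifluoromethanesulfonate, CC[Si](CC)(CC)OS(=O)(=O)C(F)(F)F
Why: Silylation of a hindered tertiary alcohol with a silyl triflate and 2,6-lutidine is routine and leaves the primary iodide untouched.

Step 7
Reactants: 14 2-chloro-1,1-dimethoxyethane (chloroacetaldehyde dimethyl acetal); 13 triethyl[(4-iodo-2-methylbutan-2-yl)oxy]silane
Product: 16 1-methoxy-5-methyl-5-(triethylsilyloxy)hex-1-yne, via lithium methoxyacetylide 15 (not isolated)
Conditions: Et2NH, n-BuLi (3 equiv each), THF, 0 °C; 14, 0 °C to rt; then 13, HMPA, 0 °C to rt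
Reagents that add atoms: none
Why: Three equivalents of LiNEt2 convert acetal 14 by twofold elimination and deprotonation into lithium methoxyacetylide 15, which is alkylated by primary iodide 13 in the presence of HMPA (SN2 acetylide alkylation, the standard route to 1-alkoxy-1-alkynes).

Step 8
Reactants: 10 methyl 5-(2-diazoacetyl)-2-[2-methoxy-4-(triisopropylsilyloxy)phenyl]furan-3-carboxylate; 16 1-methoxy-5-methyl-5-(triethylsilyloxy)hex-1-yne
Product: 21 methyl 4-hydroxy-6-methoxy-2-[2-methoxy-4-(triisopropylsilyloxy)phenyl]-5-[3-methyl-3-(triethylsilyloxy)butyl]-1-benzofuran-3-carboxylate, via furylketene 17 (not isolated), via cyclobutenone 18 (not isolated), via dienylketene 19 (not isolated), via dienone tautomer 20 (not isolated)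
Conditions: 16 (1.5–2 equiv), hν (medium-pressure Hg lamp, Pyrex filter), degassed ClCH2CH2Cl, rt; then 80 °C
Reagents that add atoms: none
Why: Irradiation expels N2 from 10 and the furyl group migrates to the diazo carbon (photochemical Wolff rearrangement, C7–C7a) to give furylketene 17, whose carbonyl carbon is attacked by the nucleophilic, chain-bearing carbon of ynol ether 16 so that a polar (2+2) cycloaddition closes the transient four-membered ring of 18 (C4–C5 and C6–C7). Conrotatory four-electron opening of 18 gives dienylketene 19, and ring A closes by a six-electron disrotatory electrocyclization of 19 onto the free β-carbon of the furan (C3a–C4), after which dienone 20 enolizes to the phenol on warming. The closest known reaction type is the Danheiser benzannulation of aryl and heteroaryl diazomethyl ketones with alkoxy- or siloxyalkynes in its photochemical Wolff variant. No stereocentre is created in 21; those of 18 and 20 are transient and racemic, and the ring opening is reversible so that only the dienylketene isomer able to cyclize is drained. The one selectivity required is the regiochemistry of the (2+2) step, secured by the polarization of the ynol ether (its oxygen-bearing carbon bonds to the ketene CH), which places OH on C4, the chain on C5, OMe on C6 and H on C7. The furan offers a single carbon next to the ketene-bearing position, so the final closure has no regiochemical alternative.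

Step 9
Reactants: 21 methyl 4-hydroxy-6-methoxy-2-[2-methoxy-4-(triisopropylsilyloxy)phenyl]-5-[3-methyl-3-(triethylsilyloxy)butyl]-1-benzofuran-3-carboxylate
Product: 22 3-(hydroxymethyl)-6-methoxy-2-[2-methoxy-4-(triisopropylsilyloxy)phenyl]-5-[3-methyl-3-(triethylsilyloxy)butyl]-1-benzofuran-4-ol
Conditions: i-Bu2AlH (4 equiv), CH2Cl2, −78 to 0 °C; aq. potassium sodium tartrate work-up; used crude
Reagents that add atoms: none
Why: Excess i-Bu2AlH first deprotonates the C4 phenol and then reduces the ester to the primary alcohol (hydride reduction of an ester), the silyl ethers being inert and the tartrate work-up avoiding acid that could ionize the electron-rich carbinol.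

Step 10
Reactants: 22 3-(hydroxymethyl)-6-methoxy-2-[2-methoxy-4-(triisopropylsilyloxy)phenyl]-5-[3-methyl-3-(triethylsilyloxy)butyl]-1-benzofuran-4-ol
Product: 23 4-hydroxy-6-methoxy-2-[2-methoxy-4-(triisopropylsilyloxy)phenyl]-5-[3-methyl-3-(triethylsilyloxy)butyl]-1-benzofuran-3-carbaldehyde
Conditions: MnO2 (excess), CH2Cl2, rt
Reagents that add atoms: none
Why: MnO2 oxidizes benzylic-type carbinols (here a benzofuran-3-ylmethanol) selectively to the aldehyde and should leave the phenol and both silyl ethers alone (allylic/benzylic MnO2 oxidation).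

Step 11
Reactants: 23 4-hydroxy-6-methoxy-2-[2-methoxy-4-(triisopropylsilyloxy)phenyl]-5-[3-methyl-3-(triethylsilyloxy)butyl]-1-benzofuran-3-carbaldehyde
Product: 24 4-hydroxy-2-(4-hydroxy-2-methoxyphenyl)-5-(3-hydroxy-3-methylbutyl)-6-methoxy-1-benzofuran-3-carbaldehyde (target)
Conditions: TBAF, AcOH (1:1, excess), THF, 0 °C to rt
Reagents that add atoms: none
Why: Fluoride cleaves both the aryl triisopropylsilyl ether and the tertiary triethylsilyl ether (fluoride-mediated desilylation), and the acetic acid buffer keeps the medium neither basic enough to harm the hydroxy aldehyde nor acidic enough to close the tertiary alcohol onto the C4 phenol.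

**Compound list**

1 | 4-bromo-3-methoxyphenol | COc1cc(O)ccc1Br | starting material
2 | (4-bromo-3-methoxyphenoxy)triisopropylsilane | COc1cc(O[Si](C(C)C)(C(C)C)C(C)C)ccc1Br | intermediate
3 | methyl furan-3-carboxylate | COC(=O)c1ccoc1 | starting material
4 | chloro[3-(methoxycarbonyl)furan-2-yl]magnesium (LiCl complex) | COC(=O)c1ccoc1[Mg]Cl | intermediate (not isolated)
5 | chloro[3-(methoxycarbonyl)furan-2-yl]zinc | COC(=O)c1ccoc1[Zn]Cl | intermediate (not isolated)
6 | methyl 2-[2-methoxy-4-(triisopropylsilyloxy)phenyl]furan-3-carboxylate | COC(=O)c1ccoc1-c1ccc(O[Si](C(C)C)(C(C)C)C(C)C)cc1OC | intermediate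
7 | chloro{4-(methoxycarbonyl)-5-[2-methoxy-4-(triisopropylsilyloxy)phenyl]furan-2-yl}magnesium (LiCl complex) | COC(=O)c1cc([Mg]Cl)oc1-c1ccc(O[Si](C(C)C)(C(C)C)C(C)C)cc1OC | intermediate (not isolated)
8 | 4-(methoxycarbonyl)-5-[2-methoxy-4-(triisopropylsilyloxy)phenyl]furan-2-carboxylic acid | COC(=O)c1cc(C(=O)O)oc1-c1ccc(O[Si](C(C)C)(C(C)C)C(C)C)cc1OC | intermediate
9 | methyl 5-(chlorocarbonyl)-2-[2-methoxy-4-(triisopropylsilyloxy)phenyl]furan-3-carboxylate | COC(=O)c1cc(C(Cl)=O)oc1-c1ccc(O[Si](C(C)C)(C(C)C)C(C)C)cc1OC | intermediate (not isolated)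
10 | methyl 5-(2-diazoacetyl)-2-[2-methoxy-4-(triisopropylsilyloxy)phenyl]furan-3-carboxylate | COC(=O)c1cc(C(=O)C=[N+]=[N-])oc1-c1ccc(O[Si](C(C)C)(C(C)C)C(C)C)cc1OC | intermediate
11 | 3-methylbutane-1,3-diol | CC(C)(O)CCO | starting material
12 | 4-iodo-2-methylbutan-2-ol | CC(C)(O)CCI | intermediate
13 | triethyl[(4-iodo-2-methylbutan-2-yl)oxy]silane | CC[Si](CC)(CC)OC(C)(C)CCI | intermediate
14 | 2-chloro-1,1-dimethoxyethane | COC(CCl)OC | starting material
15 | lithium methoxyacetylide | [Li]C#COC | intermediate (not isolated)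
16 | 1-methoxy-5-methyl-5-(triethylsilyloxy)hex-1-yne | COC#CCCC(C)(C)O[Si](CC)(CC)CC | intermediate
17 | methyl 2-[2-methoxy-4-(triisopropylsilyloxy)phenyl]-5-(2-oxoethenyl)furan-3-carboxylate (furylketene) | COC(=O)c1cc(C=C=O)oc1-c1ccc(O[Si](C(C)C)(C(C)C)C(C)C)cc1OC | intermediate (not isolated)
18 | methyl 5-{2-methoxy-3-[3-methyl-3-(triethylsilyloxy)butyl]-4-oxocyclobut-2-en-1-yl}-2-[2-methoxy-4-(triisopropylsilyloxy)phenyl]furan-3-carboxylate (racemic) | O=C1C(CCC(C)(C)O[Si](CC)(CC)CC)=C(OC)C1c1cc(C(=O)OC)c(-c2ccc(O[Si](C(C)C)(C(C)C)C(C)C)cc2OC)o1 | intermediate (not isolated)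
19 | methyl 5-{(1E)-2-methoxy-3-[3-methyl-3-(triethylsilyloxy)butyl]-4-oxobuta-1,3-dien-1-yl}-2-[2-methoxy-4-(triisopropylsilyloxy)phenyl]furan-3-carboxylate (dienylketene, furyl cis to the ketene unit) | O=C=C(CCC(C)(C)O[Si](CC)(CC)CC)/C(OC)=C\c1cc(C(=O)OC)c(-c2ccc(O[Si](C(C)C)(C(C)C)C(C)C)cc2OC)o1 | intermediate (not isolated)
20 | methyl 6-methoxy-2-[2-methoxy-4-(triisopropylsilyloxy)phenyl]-5-[3-methyl-3-(triethylsilyloxy)butyl]-4-oxo-3a,4-dihydro-1-benzofuran-3-carboxylate (racemic keto tautomer) | COC(=O)C1=C(-c2ccc(O[Si](C(C)C)(C(C)C)C(C)C)cc2OC)OC2=CC(OC)=C(CCC(C)(C)O[Si](CC)(CC)CC)C(=O)C12 | intermediate (not isolated)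
21 | methyl 4-hydroxy-6-methoxy-2-[2-methoxy-4-(triisopropylsilyloxy)phenyl]-5-[3-methyl-3-(triethylsilyloxy)butyl]-1-benzofuran-3-carboxylate | COC(=O)c1c(-c2ccc(O[Si](C(C)C)(C(C)C)C(C)C)cc2OC)oc2cc(OC)c(CCC(C)(C)O[Si](CC)(CC)CC)c(O)c12 | intermediate
22 | 3-(hydroxymethyl)-6-methoxy-2-[2-methoxy-4-(triisopropylsilyloxy)phenyl]-5-[3-methyl-3-(triethylsilyloxy)butyl]-1-benzofuran-4-ol | OCc1c(-c2ccc(O[Si](C(C)C)(C(C)C)C(C)C)cc2OC)oc2cc(OC)c(CCC(C)(C)O[Si](CC)(CC)CC)c(O)c12 | intermediate
23 | 4-hydroxy-6-methoxy-2-[2-methoxy-4-(triisopropylsilyloxy)phenyl]-5-[3-methyl-3-(triethylsilyloxy)butyl]-1-benzofuran-3-carbaldehyde | O=Cc1c(-c2ccc(O[Si](C(C)C)(C(C)C)C(C)C)cc2OC)oc2cc(OC)c(CCC(C)(C)O[Si](CC)(CC)CC)c(O)c12 | intermediate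
24 | 4-hydroxy-2-(4-hydroxy-2-methoxyphenyl)-5-(3-hydroxy-3-methylbutyl)-6-methoxy-1-benzofuran-3-carbaldehyde | COc1cc(O)ccc1-c1oc2cc(OC)c(CCC(C)(C)O)c(O)c2c1C=O | target

**Step count**

Total step count: 11. Longest linear sequence: 8 steps (steps 1, 2, 3, 4, 8, 9, 10, 11).

**Steps most likely to fail**

Step 8. The strongly absorbing arylfuran chromophore, and later the benzofuran product, may screen the diazoketone, so that ketene formation becomes slow. The furylketene may then be lost to dimerization or to acylation of the product phenol before the ynol ether captures it. The fallback separates ketene generation from light. Starting from 10, a silver-promoted Wolff rearrangement in wet solvent (PhCO2Ag, Et3N, THF/H2O) should give {4-(methoxycarbonyl)-5-[2-methoxy-4-(triisopropylsilyloxy)phenyl]furan-2-yl}acetic acid F1. Oxalyl chloride with catalytic DMF converts it into methyl 5-(2-chloro-2-oxoethyl)-2-[2-methoxy-4-(triisopropylsilyloxy)phenyl]furan-3-carboxylate F2. Slow addition of Et3N to F2 and alkyne 16 in toluene in the dark generates ketene 17 by dehydrochlorination, and 17 is trapped as cyclobutenone 18. Heating 18 in toluene (80–110 °C) carries it through 19 and 20, and the sequence comes back to the route at 21.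

Step 3. Deprotonation may occur at C4 next to the ester instead of at C5, or the furylmagnesium species may add to the ester of a second molecule before CO2 is admitted. The fallback replaces deprotonation by sterically governed C–H borylation. Starting from 6, B2pin2 with [Ir(OMe)(cod)]2 and 4,4'-di-tert-butyl-2,2'-bipyridine should borylate the only unhindered heteroaryl α C–H to give methyl 2-[2-methoxy-4-(triisopropylsilyloxy)phenyl]-5-(4,4,5,5-tetramethyl-1,3,2-dioxaborolan-2-yl)furan-3-carboxylate F3. Carboxylation of F3 with CO2 ((IPr)CuCl, KOMe, THF, 65 °C, then cold dilute HCl) comes back to the route at 8.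

Step 9. After the phenol has consumed hydride, reduction of the chelated, hydrogen-bonded vinylogous carbonate may stall. Alternatively the aluminium phenoxide may assist ionization of the electron-rich carbinol, leading to over-reduction or decomposition on work-up. The fallback masks the phenol before reduction. Starting from 21, TESOTf and 2,6-lutidine should give methyl 6-methoxy-2-[2-methoxy-4-(triisopropylsilyloxy)phenyl]-5-[3-methyl-3-(triethylsilyloxy)butyl]-4-(triethylsilyloxy)-1-benzofuran-3-carboxylate F4. i-Bu2AlH at −78 °C then reduces the unchelated ester to {6-methoxy-2-[2-methoxy-4-(triisopropylsilyloxy)phenyl]-5-[3-methyl-3-(triethylsilyloxy)butyl]-4-(triethylsilyloxy)-1-benzofuran-3-yl}methanol F5. MnO2 oxidizes F5 to 6-methoxy-2-[2-methoxy-4-(triisopropylsilyloxy)phenyl]-5-[3-methyl-3-(triethylsilyloxy)butyl]-4-(triethylsilyloxy)-1-benzofuran-3-carbaldehyde F6. Buffered TBAF/AcOH removes all three silyl groups, and the sequence comes back to the route at 24.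

**Further compounds**

F1 | step 8 | {4-(methoxycarbonyl)-5-[2-methoxy-4-(triisopropylsilyloxy)phenyl]furan-2-yl}acetic acid | COC(=O)c1cc(CC(=O)O)oc1-c1ccc(O[Si](C(C)C)(C(C)C)C(C)C)cc1OC
F2 | step 8 | methyl 5-(2-chloro-2-oxoethyl)-2-[2-methoxy-4-(triisopropylsilyloxy)phenyl]furan-3-carboxylate | COC(=O)c1cc(CC(Cl)=O)oc1-c1ccc(O[Si](C(C)C)(C(C)C)C(C)C)cc1OC
F3 | step 3 | methyl 2-[2-methoxy-4-(triisopropylsilyloxy)phenyl]-5-(4,4,5,5-tetramethyl-1,3,2-dioxaborolan-2-yl)furan-3-carboxylate | COC(=O)c1cc(B2OC(C)(C)C(C)(C)O2)oc1-c1ccc(O[Si](C(C)C)(C(C)C)C(C)C)cc1OC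
F4 | step 9 | methyl 6-methoxy-2-[2-methoxy-4-(triisopropylsilyloxy)phenyl]-5-[3-methyl-3-(triethylsilyloxy)butyl]-4-(triethylsilyloxy)-1-benzofuran-3-carboxylate | COC(=O)c1c(-c2ccc(O[Si](C(C)C)(C(C)C)C(C)C)cc2OC)oc2cc(OC)c(CCC(C)(C)O[Si](CC)(CC)CC)c(O[Si](CC)(CC)CC)c12
F5 | step 9 | {6-methoxy-2-[2-methoxy-4-(triisopropylsilyloxy)phenyl]-5-[3-methyl-3-(triethylsilyloxy)butyl]-4-(triethylsilyloxy)-1-benzofuran-3-yl}methanol | OCc1c(-c2ccc(O[Si](C(C)C)(C(C)C)C(C)C)cc2OC)oc2cc(OC)c(CCC(C)(C)O[Si](CC)(CC)CC)c(O[Si](CC)(CC)CC)c12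
F6 | step 9 | 6-methoxy-2-[2-methoxy-4-(triisopropylsilyloxy)phenyl]-5-[3-methyl-3-(triethylsilyloxy)butyl]-4-(triethylsilyloxy)-1-benzofuran-3-carbaldehyde | O=Cc1c(-c2ccc(O[Si](C(C)C)(C(C)C)C(C)C)cc2OC)oc2cc(OC)c(CCC(C)(C)O[Si](CC)(CC)CC)c(O[Si](CC)(CC)CC)c12
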